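**Retrosynthetic overview** (ring A = cyclohexadienone ring, ring B = benzene ring of the chromene, ring C = pyran ring)
1. Target ⇒ achiral methylene-bridged bis(acylphloroglucinol) with ring A still aromatic, plus prenol; a catalytic asymmetric dearomative prenylation is the last step and sets the only stereocentre.
2. Methylene bridge ⇒ chromene half (rings B/C) as Mannich base / ortho-quinone methide, plus the C-methyl acylphloroglucinol (ring A precursor).
3. Both halves ⇒ one common intermediate, isobutyrylphloroglucinol (prenal annulation gives ring C; C-methylation gives the ring A precursor).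
4. Isobutyrylphloroglucinol ⇒ cyclopentane-1,2,4-trione + 1-diazo-3-methylbutan-2-one by a one-carbon ring expansion (1,2-shift of a ring carbon, five- to six-membered, then aromatisation); the diazoketone ⇒ isobutyryl chloride + CH2N2.
5. Ring order: carbocycles of A and B (same ring expansion) → ring C → bridge → dearomatisation of ring A.

Assumption: cyclopentane-1,2,4-trione is taken as a purchasable catalogue chemical (handled as its enol), and the sense of induction of the chiral ligand in the last step is assumed and would be confirmed by ECD.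

**Step 1**
Reactants: 1 2-methylpropanoyl chloride (isobutyryl chloride)
Product: 2 1-diazo-3-methylbutan-2-one
Conditions: CH2N2 (2.5 equiv), Et2O, 0 °C to rt
Reagents that add atoms: diazomethane, C=[N+]=[N-]
Why: Arndt–Eistert-type acylation of diazomethane, in which the acid chloride acylates the diazo carbon and a second equivalent of CH2N2 takes up the HCl as CH3Cl and N2.

**Step 2**
Reactants: 3 cyclopentane-1,2,4-trione; 2 1-diazo-3-methylbutan-2-one
Product: 5 1-(2,4,6-trihydroxyphenyl)-2-methylpropan-1-one (isobutyrylphloroglucinol), via acyltrione 4 (not isolated)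
Conditions: Sc(OTf)3 (10 mol %), 2 (1.2 equiv) added over 2 h, CH2Cl2–MeCN 4:1, −20 °C to rt
Reagents that add atoms: none
Why: Proposed new method: aromatising one-carbon ring expansion of a cyclic vicinal dione by an α-diazoketone; Sc(OTf)3 chelates the α-oxo-enol unit of 3 (oxygens on C1 and C2), the diazo carbon of 2 adds to the activated C1 carbonyl, and the adjacent oxygen-bearing sp2 carbon C2 (electron-rich, a far better migrating group than the C5 methylene flanked by a second carbonyl) undergoes a 1,2-shift to the diazonium carbon with loss of N2, so the new carbon carrying the isobutyryl group is inserted between two C–O carbons and the five-membered ring becomes six-membered acyltrione 4, which tautomerises irreversibly to the phloroglucinol (no stereocentre formed); closest known reaction type: Tiffeneau–Demjanov / Büchner–Curtius–Schlotterbeck diazo homologation with acyl migration, as in the ring enlargement of indane-1,2,3-trione to 2-hydroxy-1,4-naphthoquinones and the Lewis-acid-catalysed ring expansion of isatins with diazo compounds.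

**Step 3**
Reactants: 5 1-(2,4,6-trihydroxyphenyl)-2-methylpropan-1-one; 6 3-methylbut-2-enal (prenal)
Product: 8 1-(5,7-dihydroxy-2,2-dimethyl-2H-chromen-8-yl)-2-methylpropan-1-one, via oxatriene 7 (not isolated)
Conditions: 6 (1.5 equiv), ethylenediammonium diacetate (10 mol %), toluene, 110 °C; chromatography
Reagents that add atoms: none
Why: Knoevenagel-type condensation at a free ring carbon gives oxatriene 7, which closes by oxa-6π electrocyclisation through the oxygen ortho to the acyl group (standard 2H-chromene synthesis from phenols and prenal), the 6-acyl regioisomer from closure through the para oxygen being removed by chromatography.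

**Step 4**
Reactants: 5 1-(2,4,6-trihydroxyphenyl)-2-methylpropan-1-one
Product: 9 1-(2,4,6-trihydroxy-3-methylphenyl)-2-methylpropan-1-one
Conditions: NaOMe (1.1 equiv), MeI (1.0 equiv), MeOH, 0 °C to rt
Reagents that add atoms: iodomethane, CI
Why: C-alkylation of the ambident phloroglucinolate (SN2); the two free ring carbons are equivalent, so one equivalent of MeI gives the mono-C-methyl compound, separated from a little dimethylated material.

**Step 5**
Reactants: 8 1-(5,7-dihydroxy-2,2-dimethyl-2H-chromen-8-yl)-2-methylpropan-1-one; 9 1-(2,4,6-trihydroxy-3-methylphenyl)-2-methylpropan-1-one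
Product: 12 1-[3-{[5,7-dihydroxy-2,2-dimethyl-8-(2-methylpropanoyl)-2H-chromen-6-yl]methyl}-2,4,6-trihydroxy-5-methylphenyl]-2-methylpropan-1-one, via Mannich base 10 (not isolated), via quinone methide 11 (not isolated)
Conditions: 8, CH2(NMe2)2 (1.1 equiv), 1,4-dioxane, 60 °C, then evaporate; 9 (1.0 equiv), 1,4-dioxane, 95 °C
Reagents that add atoms: bis(dimethylamino)methane, CN(C)CN(C)C
Why: Mannich aminomethylation at the only free ring carbon of 8, then thermal loss of Me2NH to the ortho-quinone methide and Friedel–Crafts-type Michael addition of the only free ring carbon of 9 (the Mannich base / quinone methide route to methylene-bridged phloroglucinol dimers of the rottlerin type).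

**Step 6**
Reactants: 12 1-[3-{[5,7-dihydroxy-2,2-dimethyl-8-(2-methylpropanoyl)-2H-chromen-6-yl]methyl}-2,4,6-trihydroxy-5-methylphenyl]-2-methylpropan-1-one; 13 3-methylbut-2-en-1-ol (prenol)
Product: 14 (4S)-3,5-dihydroxy-4-methyl-4-(3-methylbut-2-en-1-yl)-2-(2-methylpropanoyl)-6-{[5,7-dihydroxy-2,2-dimethyl-8-(2-methylpropanoyl)-2H-chromen-6-yl]methyl}cyclohexa-2,5-dien-1-one (CNP0301804.1)
Conditions: 13 (1.05 equiv), Pd2(dba)3·CHCl3 (2.5 mol %), (R,R)-DACH-phenyl Trost ligand (7.5 mol %), Et3B (30 mol %), CH2Cl2, 0 °C to rt
Reagents that add atoms: none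
Why: Proposed new method: asymmetric dehydrative Tsuji–Trost dearomatisation, in which the zerovalent palladium–Trost ligand complex ionises Et3B-activated prenol and the ring A phenoxide attacks the CH2 terminus of the palladium-bound prenyl unit through its methyl-bearing carbon (the only fully substituted nucleophilic carbon not shielded by the diarylmethane group, and O-prenyl ethers re-ionise so C-alkylation is the sink), while the ligand amide N–H binds the phenoxide oxygen para to the acyl group and the ortho OH stays chelated to the acyl carbonyl, so the two faces of ring A are differentiated and the (S) quaternary centre is set under catalyst control (the mirror-image ligand is used if the sense proves opposite); closest known reaction types: Pd/Et3B C-allylation of phloroglucinol with allyl alcohols, asymmetric allylic dearomatisation of 3-substituted indoles (allyl alcohol/borane) and of naphthols, and asymmetric prenylation of oxindoles with Trost ligands.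

**Compound list**
1 | 2-methylpropanoyl chloride (isobutyryl chloride) | CC(C)C(Cl)=O | starting material
2 | 1-diazo-3-methylbutan-2-one | CC(C)C(=O)C=[N+]=[N-] | intermediate
3 | cyclopentane-1,2,4-trione (enol: 2-hydroxycyclopent-2-ene-1,4-dione) | O=C1CC(=O)C(=O)C1 | starting material
4 | 2-(2-methylpropanoyl)cyclohexane-1,3,5-trione (acyltrione, formed in the flask) | CC(C)C(=O)C1C(=O)CC(=O)CC1=O | intermediate
5 | 1-(2,4,6-trihydroxyphenyl)-2-methylpropan-1-one | CC(C)C(=O)c1c(O)cc(O)cc1O | intermediate
6 | 3-methylbut-2-enal | CC(C)=CC=O | starting material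
7 | 3,5-dihydroxy-6-(3-methylbut-2-en-1-ylidene)-2-(2-methylpropanoyl)cyclohexa-2,4-dien-1-one (oxatriene, formed in the flask) | CC(C)C(=O)C1=C(O)C=C(O)C(=CC=C(C)C)C1=O | intermediate
8 | 1-(5,7-dihydroxy-2,2-dimethyl-2H-chromen-8-yl)-2-methylpropan-1-one | CC(C)C(=O)c1c(O)cc(O)c2C=CC(C)(C)Oc12 | intermediate
9 | 1-(2,4,6-trihydroxy-3-methylphenyl)-2-methylpropan-1-one | CC(C)C(=O)c1c(O)cc(O)c(C)c1O | intermediate
10 | 1-{6-[(dimethylamino)methyl]-5,7-dihydroxy-2,2-dimethyl-2H-chromen-8-yl}-2-methylpropan-1-one (Mannich base, formed in the flask) | CC(C)C(=O)c1c(O)c(CN(C)C)c(O)c2C=CC(C)(C)Oc12 | intermediate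
11 | 7-hydroxy-2,2-dimethyl-6-methylidene-8-(2-methylpropanoyl)-2H-chromen-5(6H)-one (ortho-quinone methide, formed in the flask) | C=C1C(O)=C(C(=O)C(C)C)C2=C(C=CC(C)(C)O2)C1=O | intermediate
12 | 1-[3-{[5,7-dihydroxy-2,2-dimethyl-8-(2-methylpropanoyl)-2H-chromen-6-yl]methyl}-2,4,6-trihydroxy-5-methylphenyl]-2-methylpropan-1-one | CC(C)C(=O)c1c(O)c(C)c(O)c(Cc2c(O)c(C(=O)C(C)C)c3OC(C)(C)C=Cc3c2O)c1O | intermediate
13 | 3-methylbut-2-en-1-ol | CC(C)=CCO | starting material
14 | (4S)-3,5-dihydroxy-4-methyl-4-(3-methylbut-2-en-1-yl)-2-(2-methylpropanoyl)-6-{[5,7-dihydroxy-2,2-dimethyl-8-(2-methylpropanoyl)-2H-chromen-6-yl]methyl}cyclohexa-2,5-dien-1-one | CC(C)=CC[C@@]1(C)C(O)=C(Cc2c(O)c3c(c(C(=O)C(C)C)c2O)OC(C)(C)C=C3)C(=O)C(C(=O)C(C)C)=C1O | target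

**Totals**
Total step count: 6. Longest linear sequence: 5 steps (1 → 2 → 3 or 4 → 5 → 6).

**Steps most likely to fail, with fallbacks**

Step 2 (proposed new ring expansion; risks are O-alkylation of the acidic enol and migration of the wrong ring carbon). Fallback by known chemistry, setting out from 1 and returning at 5: 1 is methanolysed to methyl 2-methylpropanoate F1. F1 acylates the dilithio dianion of pentane-2,4-dione (LiN(iPr)2, THF, −78 to 0 °C; Hauser–Harris terminal acylation) to give 7-methyloctane-2,4,6-trione F2. The trianion of F2 (LiN(iPr)2, 3.3 equiv) is carboxylated at the terminal CH3 with CO2 and the acid is esterified with CH2N2 to methyl 8-methyl-3,5,7-trioxononanoate F3. Mg(OMe)2 in MeOH then closes the ring by intramolecular Claisen condensation (C6 onto the ester, the biomimetic polyketide cyclisation), and enolisation gives 5.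

Step 6 (proposed new asymmetric dearomative prenylation; risks are low enantioselectivity and O- or wrong-carbon prenylation). Fallback by known chemistry, setting out from 9 and returning at 14: 9 is prenylated at the methyl-bearing carbon with 1-bromo-3-methylbut-2-ene and NaOMe in MeOH (classical dearomative C-alkylation, separated from the ring-prenylated isomer) to give racemic 3,5-dihydroxy-4-methyl-4-(3-methylbut-2-en-1-yl)-2-(2-methylpropanoyl)cyclohexa-2,5-dien-1-one F6. Preparative HPLC on an amylose carbamate chiral phase gives (4S)-3,5-dihydroxy-4-methyl-4-(3-methylbut-2-en-1-yl)-2-(2-methylpropanoyl)cyclohexa-2,5-dien-1-one F7 (assigned by ECD). F7 is heated with Mannich base 10 (made from 8 as in step 5) in 1,4-dioxane at 95 °C, where its free enolic carbon adds to quinone methide 11, giving 14 directly.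

Step 3 (regiochemistry of pyran closure; the 6-acyl isomer may dominate). Fallback setting out from 5 and returning at 8: 5 is silylated selectively at the non-chelated para hydroxyl (TBSCl, imidazole, CH2Cl2, 0 °C) to give 1-[4-(tert-butyldimethylsilyloxy)-2,6-dihydroxyphenyl]-2-methylpropan-1-one F4. With prenal and ethylenediammonium diacetate only an ortho oxygen can now close the pyran ring, giving 1-[5-(tert-butyldimethylsilyloxy)-7-hydroxy-2,2-dimethyl-2H-chromen-8-yl]-2-methylpropan-1-one F5 as a single regioisomer. Bu4NF (THF, 0 °C) frees 8.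

**Further compounds**
F1 | step 2 | methyl 2-methylpropanoate | COC(=O)C(C)C
F2 | step 2 | 7-methyloctane-2,4,6-trione | CC(C)C(=O)CC(=O)CC(C)=O
F3 | step 2 | methyl 8-methyl-3,5,7-trioxononanoate | COC(=O)CC(=O)CC(=O)CC(=O)C(C)C
F4 | step 3 | 1-[4-(tert-butyldimethylsilyloxy)-2,6-dihydroxyphenyl]-2-methylpropan-1-one | CC(C)C(=O)c1c(O)cc(O[Si](C)(C)C(C)(C)C)cc1O
F5 | step 3 | 1-[5-(tert-butyldimethylsilyloxy)-7-hydroxy-2,2-dimethyl-2H-chromen-8-yl]-2-methylpropan-1-one | CC(C)C(=O)c1c(O)cc(O[Si](C)(C)C(C)(C)C)c2C=CC(C)(C)Oc12
F6 | step 6 | racemic 3,5-dihydroxy-4-methyl-4-(3-methylbut-2-en-1-yl)-2-(2-methylpropanoyl)cyclohexa-2,5-dien-1-one | CC(C)=CCC1(C)C(O)=CC(=O)C(C(=O)C(C)C)=C1O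
F7 | step 6 | (4S)-3,5-dihydroxy-4-methyl-4-(3-methylbut-2-en-1-yl)-2-(2-methylpropanoyl)cyclohexa-2,5-dien-1-one | CC(C)=CC[C@@]1(C)C(O)=CC(=O)C(C(=O)C(C)C)=C1O
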